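The decalin is disconnected at its ring-fusion bond, between the quaternary carbon carrying the angular methyl and the neighbouring ring-fusion CH. That bond is the Michael bond of a Robinson-type retron: the quaternary carbon is the α-carbon of an aldehyde (its CHO carbon becomes the CH–CH2OAr carbon), the CH is the β-carbon of an ethyl enone whose carbonyl marks the later ring alkene and whose CH2CH3 becomes the vinylic methyl. One amine-catalysed domino (Michael addition, ring-closing Michael addition, aldol condensation) therefore converts propanal and an acyclic dienedione into the trans-fused gem-dimethyl enedione in a single operation. Axial conjugate addition of a hydroxymethyl equivalent, enol triflate reduction and Mitsunobu etherification with isofraxidin complete the route.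

Key step: step 4

Remark: the sense of asymmetric induction of the quinine-derived primary amine in step 4 is assumed, not derived; its quinidine-derived pseudoenantiomer would be used if the opposite sense results.

Step 1
Reactants: 1 2-methyl-1-(trimethylsilyloxy)prop-1-ene; 2 prop-2-enal (acrolein)
Product: 3 3-hydroxy-2,2-dimethylpent-4-enal (racemic)
Conditions: Sc(OTf)3 (5 mol %), CH2Cl2, −78 °C; then 1 M HCl, THF, 0 °C
Reagents that add atoms: none
Why: Lewis-acid-catalysed Mukaiyama aldol addition, in which the aldehyde-derived silyl enol ether attacks the activated enal 1,2 and creates the gem-dimethyl quaternary carbon; the racemic allylic carbinol is oxidised away in step 3, so no stereocontrol is needed.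

Step 2
Reactants: 3 3-hydroxy-2,2-dimethylpent-4-enal; 4 dimethyl (2-oxobutyl)phosphonate
Product: 5 (4E)-7-hydroxy-6,6-dimethylnona-4,8-dien-3-one (racemic)
Conditions: LiCl, i-Pr2NEt, MeCN, rt
Reagents that add atoms: none
Why: Horner–Wadsworth–Emmons olefination of the non-enolisable aldehyde with the stabilised β-ketophosphonate under weak-base LiCl/amine activation should give the (E)-enone and avoid retro-aldol cleavage of the β-hydroxy aldehyde.

Step 3
Reactants: 5 (4E)-7-hydroxy-6,6-dimethylnona-4,8-dien-3-one
Product: 6 (5E)-4,4-dimethylnona-1,5-diene-3,7-dione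
Conditions: 1,1,1-triacetoxy-1,1-dihydro-1,2-benziodoxol-3(1H)-one (Dess–Martin periodinane), CH2Cl2, 0 °C to rt; used at once
Reagents that add atoms: none
Why: Dess–Martin oxidation turns the secondary allylic alcohol into the vinyl ketone under neutral, non-nucleophilic conditions, spares the enone and erases the racemic centre.

Step 4
Reactants: 6 (5E)-4,4-dimethylnona-1,5-diene-3,7-dione; 7 propanal (3 equiv)
Product: 10 (4aR,8aR)-1,1,4a,6-tetramethyl-3,4,4a,8a-tetrahydronaphthalene-2,7(1H,8H)-dione, via Michael adduct 8 (not isolated), via cyclised keto-aldehyde 9 (not isolated)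
Conditions: 9-amino-9-deoxy-epi-quinine (20 mol %), 2-fluorobenzoic acid (40 mol %), toluene, 0 °C, then 45 °C
Reagents that add atoms: none
Why: The amine forms the enamine of propanal, which adds to the unhindered vinyl ketone of 6 (Michael addition) to give 8; 8 re-forms an enamine at the now α-branched aldehyde, whose β-carbon attacks the β-carbon of the hindered enone in a 6-exo-trig Michael addition that forges the bond between the two future ring-fusion carbons and closes the gem-dimethyl cyclohexanone ring (9). The ethyl ketone then condenses through its α-CH2 with the aldehyde (6-enolexo-exo-trig aldol, loss of water), closing the 2-methylcyclohexenone ring. The closest known reaction type is the amine-catalysed Michael/Michael/aldol-condensation domino, an organocatalytic Robinson-type annulation of an α-branched aldehyde that creates a quaternary carbon. Both new stereocenters arise in the ring-closing Michael addition: a chair transition state with the aminovinyl group and the enone chain pseudo-equatorial and the methyl pseudo-axial should place CH3 and the ring-fusion H anti (trans-fused product), and the chiral amine, bound as enamine while its protonated quinuclidine holds the enone carbonyl, selects one of the two mirror-image chairs. The step needs site selectivity between the two enones, secured because the neopentyl-type enone is reached only intramolecularly, and a single productive aldol, secured because the quaternary dimethyl carbon blocks enolisation between the ketones and only the six-membered aldehyde adduct can dehydrate.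

Step 5
Reactants: 10 (4aR,8aR)-1,1,4a,6-tetramethyl-3,4,4a,8a-tetrahydronaphthalene-2,7(1H,8H)-dione
Product: 12 (4S,4aS,8aR)-4-{[dimethyl(propan-2-yloxy)silyl]methyl}-3,4a,8,8-tetramethyl-7-oxo-1,4,4a,5,6,7,8,8a-octahydronaphthalen-2-yl trifluoromethanesulfonate, via chloromagnesium enolate 11 (not isolated)
Conditions: i-PrO(Me)2SiCH2MgCl (1.5 equiv, from the chloride and Mg), CuBr·SMe2 (10 mol %), THF, −78 to −30 °C; then N-(5-chloropyridin-2-yl)-N-triflyltriflamide, −78 °C to rt
Reagents that add atoms: [(isopropoxydimethylsilyl)methyl]magnesium chloride CC(C)O[Si](C)(C)C[Mg]Cl; N-(5-chloropyridin-2-yl)-1,1,1-trifluoro-N-(trifluoromethylsulfonyl)methanesulfonamide O=S(=O)(N(c1ccc(Cl)cn1)S(=O)(=O)C(F)(F)F)C(F)(F)F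
Why: Copper-catalysed conjugate addition of the silylmethyl Grignard reagent (a hydroxymethyl anion equivalent) should occur by axial attack on the enone face anti to the axial angular methyl, setting the third stereocenter with the CH2Si arm trans to CH3, and O-sulfonylation of the regiodefined enolate 11 (conjugate addition/enolate trapping) fixes the future alkene position.

Step 6
Reactants: 12 enol triflate
Product: 13 (4aS,5R,8aR)-5-{[dimethyl(propan-2-yloxy)silyl]methyl}-1,1,4a,6-tetramethyl-3,4,4a,5,8,8a-hexahydronaphthalen-2(1H)-one
Conditions: Pd(OAc)2 (5 mol %), PPh3 (10 mol %), HCO2H, Et3N, DMF, 60 °C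
Reagents that add atoms: none
Why: Palladium-catalysed formate reduction of the enol triflate (oxidative addition, formate-to-hydride exchange, reductive elimination) replaces OTf by H and leaves the trisubstituted alkene where the enolate double bond was; ketone, silane and the allylic stereocenter are not affected.

Step 7
Reactants: 13 silyl ketone
Product: 14 (4aS,5R,8aR)-5-(hydroxymethyl)-1,1,4a,6-tetramethyl-3,4,4a,5,8,8a-hexahydronaphthalen-2(1H)-one
Conditions: 30 % aq. H2O2, KF, KHCO3, THF/MeOH (1:1), rt
Reagents that add atoms: hydrogen peroxide OO
Why: Tamao oxidation, in which the fluoride- and peroxide-activated alkoxysilane undergoes 1,2-migration of the alkyl group from silicon to oxygen, unmasks the primary alcohol without touching ketone, alkene or stereocenters.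

Step 8
Reactants: 14 hydroxymethyl ketone; 15 7-hydroxy-6,8-dimethoxy-2H-chromen-2-one (isofraxidin)
Product: 16 6,8-dimethoxy-7-{[(1R,4aR,8aS)-2,5,5,8a-tetramethyl-6-oxo-1,4,4a,5,6,7,8,8a-octahydronaphthalen-1-yl]methoxy}-2H-chromen-2-one (target)
Conditions: PPh3, DIAD, THF, 0 °C to rt
Reagents that add atoms: none
Why: Mitsunobu etherification, in which the primary alcohol is activated as an alkoxyphosphonium ion and displaced by the acidic 7-OH of the coumarin (SN2 at CH2, no stereocenter involved), should give the target.

Compound list
1 | 2-methyl-1-(trimethylsilyloxy)prop-1-ene | CC(C)=CO[Si](C)(C)C | starting material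
2 | prop-2-enal (acrolein) | C=CC=O | starting material
3 | 3-hydroxy-2,2-dimethylpent-4-enal (racemic) | C=CC(O)C(C)(C)C=O | intermediate
4 | dimethyl (2-oxobutyl)phosphonate | CCC(=O)CP(=O)(OC)OC | starting material
5 | (4E)-7-hydroxy-6,6-dimethylnona-4,8-dien-3-one (racemic) | CCC(=O)/C=C/C(C)(C)C(O)C=C | intermediate
6 | (5E)-4,4-dimethylnona-1,5-diene-3,7-dione | CCC(=O)/C=C/C(C)(C)C(=O)C=C | intermediate
7 | propanal | CCC=O | starting material
8 | (7E)-2,6,6-trimethyl-5,9-dioxoundec-7-enal (configuration at C2 not defined; it is erased on enamine formation) | CCC(=O)/C=C/C(C)(C)C(=O)CCC(C)C=O | intermediate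
9 | (1S,2R)-1,3,3-trimethyl-4-oxo-2-(2-oxobutyl)cyclohexane-1-carbaldehyde | CCC(=O)C[C@H]1C(C)(C)C(=O)CC[C@@]1(C=O)C | intermediate
10 | (4aR,8aR)-1,1,4a,6-tetramethyl-3,4,4a,8a-tetrahydronaphthalene-2,7(1H,8H)-dione | CC1=C[C@@]2(C)CCC(=O)C(C)(C)[C@@H]2CC1=O | intermediate
11 | chloromagnesium (4S,4aS,8aR)-4-{[dimethyl(propan-2-yloxy)silyl]methyl}-3,4a,8,8-tetramethyl-7-oxo-1,4,4a,5,6,7,8,8a-octahydronaphthalen-2-olate | CC(C)O[Si](C)(C)C[C@@H]1C(C)=C(O[Mg]Cl)C[C@H]2C(C)(C)C(=O)CC[C@]12C | intermediate
12 | (4S,4aS,8aR)-4-{[dimethyl(propan-2-yloxy)silyl]methyl}-3,4a,8,8-tetramethyl-7-oxo-1,4,4a,5,6,7,8,8a-octahydronaphthalen-2-yl trifluoromethanesulfonate | CC(C)O[Si](C)(C)C[C@@H]1C(C)=C(OS(=O)(=O)C(F)(F)F)C[C@H]2C(C)(C)C(=O)CC[C@]12C | intermediate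
13 | (4aS,5R,8aR)-5-{[dimethyl(propan-2-yloxy)silyl]methyl}-1,1,4a,6-tetramethyl-3,4,4a,5,8,8a-hexahydronaphthalen-2(1H)-one | CC(C)O[Si](C)(C)C[C@@H]1C(C)=CC[C@H]2C(C)(C)C(=O)CC[C@]12C | intermediate
14 | (4aS,5R,8aR)-5-(hydroxymethyl)-1,1,4a,6-tetramethyl-3,4,4a,5,8,8a-hexahydronaphthalen-2(1H)-one | OC[C@@H]1C(C)=CC[C@H]2C(C)(C)C(=O)CC[C@]12C | intermediate
15 | 7-hydroxy-6,8-dimethoxy-2H-chromen-2-one (isofraxidin) | COc1cc2ccc(=O)oc2c(OC)c1O | starting material
16 | 6,8-dimethoxy-7-{[(1R,4aR,8aS)-2,5,5,8a-tetramethyl-6-oxo-1,4,4a,5,6,7,8,8a-octahydronaphthalen-1-yl]methoxy}-2H-chromen-2-one | COc1cc2ccc(=O)oc2c(OC)c1OC[C@@H]1C(C)=CC[C@H]2C(C)(C)C(=O)CC[C@]12C | target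

Total steps: 8. Longest linear sequence: 8 steps (1 → 3 → 5 → 6 → 10 → 12 → 13 → 14 → 16).

Steps most likely to fail

Step 4. The ring-closing Michael addition joins a carbon that becomes quaternary to a neopentyl-type β-carbon. It may stall at 8 or revert, propanal may self-condense, and facial selectivity may be poor, both in the sense and level of asymmetric induction and in trans versus cis ring fusion. The fallback separates the events and takes enantiopurity from a resolution instead of from the catalyst. It sets out from 6 and 7: pyrrolidinium acetate catalyses the intermolecular Michael addition to 8, which is isolated. KOH in MeOH (reversible enolate Michael addition drained by the irreversible aldol condensation) then gives 10 as the racemate, that is together with its mirror image, the (4aS,8aS)-enedione F1. Any cis-fused isomer is removed on silica, F1 is removed by preparative chromatography on a chiral stationary phase, and the route is rejoined at 10.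

Step 5. Conjugate addition next to the quaternary centre may be slow, the Grignard reagent may add 1,2 to the saturated ketone, and the enolate may equilibrate before O-sulfonylation, with loss of regiocontrol.

Step 8. Displacement of the alkoxyphosphonium ion at the β-branched, axially disposed primary carbon may be slow, leading to recovered alcohol or elimination. The fallback uses an isolated sulfonate and SN2 displacement by the phenoxide instead of redox condensation. It sets out from 14: Tf2O and 2,6-lutidine (CH2Cl2, −78 °C) give the primary triflate F2, which the caesium salt of 15 (Cs2CO3, DMF, 0 °C to rt) displaces to give 16.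

Further compounds
F1 | step 4 | (4aS,8aS)-1,1,4a,6-tetramethyl-3,4,4a,8a-tetrahydronaphthalene-2,7(1H,8H)-dione (mirror image of 10) | CC1=C[C@]2(C)CCC(=O)C(C)(C)[C@H]2CC1=O
F2 | step 8 | trifluoromethanesulfonate of 14 | O=S(=O)(OC[C@@H]1C(C)=CC[C@H]2C(C)(C)C(=O)CC[C@]12C)C(F)(F)F
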